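**Retrosynthetic overview**
- The target is opened at the pyranone O1–C2 bond to an α-aryl-β,β-dimethoxy ketone, so the isoflavone ring is closed last.
- Key step: that acetal comes from a biomimetic Tl(III) oxidative 1,2-aryl shift of a 2'-hydroxychalcone. This replaces the usual 3-iodochromone Suzuki coupling or deoxybenzoin route.
- The chalcone comes from a Claisen–Schmidt condensation of a MOM-protected resacetophenone with a chromene-5-carbaldehyde.
- The chromene aldehyde comes from 5-hydroxyvanillin by selective 4-O-MOM protection, O-(1,1-dimethylpropargyl)ation and a propargyl Claisen/oxa-6π cascade.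
- Ring order: the 2H-pyran (chromene) ring first, the 4-pyranone ring last.

Assumption: the target SMILES has no stereocentre (the molecule is achiral), so "single enantiomer" is moot; the only stereo-elements in the route are the transient (E)-enone and racemic sp3 centres that are destroyed again.

**Step 1**
Reactants: 1 3,4-dihydroxy-5-methoxybenzaldehyde (5-hydroxyvanillin)
Product: 2 3-hydroxy-5-methoxy-4-(methoxymethoxy)benzaldehyde
Conditions: MOMCl (1.0 equiv), K2CO3 (1.0 equiv), DMF, 0 °C to rt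
Reagents that add atoms: chloromethyl methyl ether (MOMCl), COCCl
Why: Williamson-type O-alkylation under acidity control; the 4-OH is para to the formyl group and about two pKa units more acidic than the 3-OH, so one equivalent of carbonate ionises and alkylates it selectively, as in the selective 4-O-alkylations of catechol aldehydes.

**Step 2**
Reactants: 2 3-hydroxy-5-methoxy-4-(methoxymethoxy)benzaldehyde; 3 3-chloro-3-methylbut-1-yne
Product: 4 3-methoxy-4-(methoxymethoxy)-5-[(2-methylbut-3-yn-2-yl)oxy]benzaldehyde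
Conditions: 3 (2.5 equiv), K2CO3 (2 equiv), KI (0.2 equiv), CuI (5 mol%), DMF, 60 °C
Reagents that add atoms: none
Why: Cu(I)-assisted O-propargylation of a phenoxide with a tertiary propargylic chloride (copper acetylide/allenylidene-type ionisation, then O-attack at the tertiary carbon), which tolerates the aldehyde and the MOM ether.

**Step 3**
Reactants: 4 3-methoxy-4-(methoxymethoxy)-5-[(2-methylbut-3-yn-2-yl)oxy]benzaldehyde
Product: 7 7-methoxy-8-(methoxymethoxy)-2,2-dimethyl-2H-chromene-5-carbaldehyde, via 3-hydroxy-5-methoxy-4-(methoxymethoxy)-2-(3-methylbuta-1,2-dien-1-yl)benzaldehyde 5 (not isolated), via 3-methoxy-4-(methoxymethoxy)-6-(3-methylbut-2-en-1-ylidene)-5-oxocyclohexa-1,3-diene-1-carbaldehyde 6 (not isolated)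
Conditions: PhNEt2, 190 °C, 2–3 h, Ar
Reagents that add atoms: none
Why: Aromatic propargyl Claisen rearrangement ([3,3]) can only reach C-2 because the other ortho position carries OMOM; tautomerisation gives allenylphenol 5, a 1,5-H shift gives o-quinone methide 6, and oxa-6π electrocyclisation closes the 2,2-dimethyl-2H-chromene (the isovanillin-derived ether behaves the same way); no stereocentre is formed.

**Step 4**
Reactants: 8 1-(2,4-dihydroxyphenyl)ethan-1-one (2,4-dihydroxyacetophenone)
Product: 9 1-[2-hydroxy-4-(methoxymethoxy)phenyl]ethan-1-one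
Conditions: MOMCl (1.1 equiv), K2CO3 (1.2 equiv), acetone, 0 °C to rt
Reagents that add atoms: chloromethyl methyl ether (MOMCl), COCCl
Why: Selective Williamson O-alkylation; the 2-OH is locked in a hydrogen bond to the acetyl C=O and is much less nucleophilic, so only the 4-OH is protected.

**Step 5**
Reactants: 7 7-methoxy-8-(methoxymethoxy)-2,2-dimethyl-2H-chromene-5-carbaldehyde; 9 1-[2-hydroxy-4-(methoxymethoxy)phenyl]ethan-1-one
Product: 11 (E)-1-[2-hydroxy-4-(methoxymethoxy)phenyl]-3-[7-methoxy-8-(methoxymethoxy)-2,2-dimethyl-2H-chromen-5-yl]prop-2-en-1-one, via 3-hydroxy-1-[2-hydroxy-4-(methoxymethoxy)phenyl]-3-[7-methoxy-8-(methoxymethoxy)-2,2-dimethyl-2H-chromen-5-yl]propan-1-one 10 (not isolated)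
Conditions: 50% aq. KOH, EtOH, rt, 24–48 h; then AcOH to pH 6 at 0 °C
Reagents that add atoms: none
Why: Claisen–Schmidt (crossed aldol) condensation; the enolate of 9 adds to the non-enolisable aldehyde 7 to give racemic aldol 10, and E1cB loss of water gives the thermodynamically favoured (E)-enone, while the 2'-phenoxide keeps the product open-chain rather than a flavanone.

**Step 6**
Reactants: 11 (E)-1-[2-hydroxy-4-(methoxymethoxy)phenyl]-3-[7-methoxy-8-(methoxymethoxy)-2,2-dimethyl-2H-chromen-5-yl]prop-2-en-1-one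
Product: 14 7-hydroxy-3-(8-hydroxy-7-methoxy-2,2-dimethyl-2H-chromen-5-yl)-4H-chromen-4-one, via 1-[2-hydroxy-4-(methoxymethoxy)phenyl]-3,3-dimethoxy-2-[7-methoxy-8-(methoxymethoxy)-2,2-dimethyl-2H-chromen-5-yl]propan-1-one 12 (not isolated), via 3-[7-methoxy-8-(methoxymethoxy)-2,2-dimethyl-2H-chromen-5-yl]-7-(methoxymethoxy)-4H-chromen-4-one 13 (not isolated)
Conditions: Tl(NO3)3·3H2O (1.05 equiv), MeOH, –10 °C to rt, 3 h; filter; then conc. HCl (to ca. 1 M), MeOH, 50 °C, 3 h
Reagents that add atoms: none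
Why: Tl(III) oxidative rearrangement of a 2'-hydroxychalcone (biomimetic 1,2-aryl shift): methoxythallation puts Tl on Cα, the para-alkoxy aryl ring migrates from Cβ to Cα through a phenonium ion as Tl(I) leaves, and methanol traps the oxocarbenium as acetal 12; acid then closes the pyranone by 2'-OH attack on the acetal with loss of two MeOH (13) and solvolyses both MOM ethers to the achiral target, the chromene C3=C4 bond being shielded from oxythallation by the adjacent gem-dimethyl carbon.

**Compound list**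
1 | 3,4-dihydroxy-5-methoxybenzaldehyde (5-hydroxyvanillin) | COc1cc(C=O)cc(O)c1O | starting material
2 | 3-hydroxy-5-methoxy-4-(methoxymethoxy)benzaldehyde | COCOc1c(O)cc(C=O)cc1OC | intermediate
3 | 3-chloro-3-methylbut-1-yne | CC(C)(Cl)C#C | starting material
4 | 3-methoxy-4-(methoxymethoxy)-5-[(2-methylbut-3-yn-2-yl)oxy]benzaldehyde | COCOc1c(OC)cc(C=O)cc1OC(C)(C)C#C | intermediate
5 | 3-hydroxy-5-methoxy-4-(methoxymethoxy)-2-(3-methylbuta-1,2-dien-1-yl)benzaldehyde | COCOc1c(OC)cc(C=O)c(C=C=C(C)C)c1O | intermediate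
6 | 3-methoxy-4-(methoxymethoxy)-6-(3-methylbut-2-en-1-ylidene)-5-oxocyclohexa-1,3-diene-1-carbaldehyde (o-quinone methide, exocyclic geometry undefined) | O=CC1=CC(OC)=C(OCOC)C(=O)C1=CC=C(C)C | intermediate
7 | 7-methoxy-8-(methoxymethoxy)-2,2-dimethyl-2H-chromene-5-carbaldehyde | COCOc1c(OC)cc(C=O)c2C=CC(C)(C)Oc12 | intermediate
8 | 1-(2,4-dihydroxyphenyl)ethan-1-one (2,4-dihydroxyacetophenone) | CC(=O)c1ccc(O)cc1O | starting material
9 | 1-[2-hydroxy-4-(methoxymethoxy)phenyl]ethan-1-one | CC(=O)c1ccc(OCOC)cc1O | intermediate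
10 | 3-hydroxy-1-[2-hydroxy-4-(methoxymethoxy)phenyl]-3-[7-methoxy-8-(methoxymethoxy)-2,2-dimethyl-2H-chromen-5-yl]propan-1-one (racemic) | COCOc1ccc(C(=O)CC(O)c2cc(OC)c(OCOC)c3OC(C)(C)C=Cc23)c(O)c1 | intermediate
11 | (E)-1-[2-hydroxy-4-(methoxymethoxy)phenyl]-3-[7-methoxy-8-(methoxymethoxy)-2,2-dimethyl-2H-chromen-5-yl]prop-2-en-1-one | COCOc1ccc(C(=O)/C=C/c2cc(OC)c(OCOC)c3OC(C)(C)C=Cc23)c(O)c1 | intermediate
12 | 1-[2-hydroxy-4-(methoxymethoxy)phenyl]-3,3-dimethoxy-2-[7-methoxy-8-(methoxymethoxy)-2,2-dimethyl-2H-chromen-5-yl]propan-1-one (racemic) | COCOc1ccc(C(=O)C(C(OC)OC)c2cc(OC)c(OCOC)c3OC(C)(C)C=Cc23)c(O)c1 | intermediate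
13 | 3-[7-methoxy-8-(methoxymethoxy)-2,2-dimethyl-2H-chromen-5-yl]-7-(methoxymethoxy)-4H-chromen-4-one | COCOc1ccc2c(c1)occ(-c1cc(OC)c(OCOC)c3OC(C)(C)C=Cc13)c2=O | intermediate
14 | 7-hydroxy-3-(8-hydroxy-7-methoxy-2,2-dimethyl-2H-chromen-5-yl)-4H-chromen-4-one | COc1cc(-c2coc3cc(O)ccc3c2=O)c2c(c1O)OC(C)(C)C=C2 | target

**Totals**
Total step count: 6. Longest linear sequence: 5 steps (steps 1, 2, 3, 5, 6, from 1 to 14).

**Three steps most likely to fail**

Step 6 is the main risk. Tl(III) could oxythallate the chromene olefin or oxidise a phenol unmasked early by the nitric acid formed, and thallium salts are highly toxic. The fallback sets out from 11 and comes back at 14. It replaces the oxidative aryl shift by a redox-neutral 1,2-acyl shift. The 2'-OH of 11 is capped (NaH, MOMCl, THF, 0 °C) to give (E)-1-[2,4-bis(methoxymethoxy)phenyl]-3-[7-methoxy-8-(methoxymethoxy)-2,2-dimethyl-2H-chromen-5-yl]prop-2-en-1-one F1. Weitz–Scheffer epoxidation (30% H2O2, NaOH, MeOH/THF, 0 °C) attacks only the electron-poor enone and gives racemic trans-[2,4-bis(methoxymethoxy)phenyl]{3-[7-methoxy-8-(methoxymethoxy)-2,2-dimethyl-2H-chromen-5-yl]oxiran-2-yl}methanone F2. BF3·OEt2 (CH2Cl2, –40 °C, minutes) opens the epoxide at the para-alkoxybenzylic carbon and the aroyl group shifts (chalcone-epoxide rearrangement) to 3-[2,4-bis(methoxymethoxy)phenyl]-2-[7-methoxy-8-(methoxymethoxy)-2,2-dimethyl-2H-chromen-5-yl]-3-oxopropanal F3. HCl/MeOH at 50 °C then removes the three MOM groups and cyclodehydrates to 14.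

Step 1 may give a mixture of 4-O-, 3-O- and bis-MOM products. The fallback sets out from 1 and comes back at 4, with the order of the two O-alkylations reversed by dianion chemistry. Compound 1 with NaH (2.1 equiv) in DMSO gives the dianion, whose 3-phenoxide is not conjugated with the formyl group and is the more nucleophilic oxygen. One equivalent of 3 with catalytic CuI then gives 4-hydroxy-3-methoxy-5-[(2-methylbut-3-yn-2-yl)oxy]benzaldehyde F4. MOMCl/i-Pr2NEt (CH2Cl2, 0 °C) caps the remaining 4-OH to give 4. The dianion alkylation with a tertiary propargylic chloride is the least precedented part of this fallback.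

Step 3 may suffer from MOM loss or decomposition at 190 °C, or from benzofuran formation from 5. The fallback sets out from 4 and comes back at 7, using a lower-temperature allyl Claisen and an oxidative ring closure. Lindlar semi-hydrogenation (H2, Pd/CaCO3–Pb, quinoline, EtOAc) gives 3-methoxy-4-(methoxymethoxy)-5-[(2-methylbut-3-en-2-yl)oxy]benzaldehyde F5. Aromatic Claisen rearrangement (xylene, 120–130 °C) gives 3-hydroxy-5-methoxy-4-(methoxymethoxy)-2-(3-methylbut-2-en-1-yl)benzaldehyde F6. DDQ (1.1 equiv, toluene, 80 °C) abstracts the benzylic hydride to regenerate o-quinone methide 6, which electrocyclises to 7.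

**Further compounds**
F1 | step 6 | (E)-1-[2,4-bis(methoxymethoxy)phenyl]-3-[7-methoxy-8-(methoxymethoxy)-2,2-dimethyl-2H-chromen-5-yl]prop-2-en-1-one | COCOc1ccc(C(=O)/C=C/c2cc(OC)c(OCOC)c3OC(C)(C)C=Cc23)c(OCOC)c1
F2 | step 6 | trans-[2,4-bis(methoxymethoxy)phenyl]{3-[7-methoxy-8-(methoxymethoxy)-2,2-dimethyl-2H-chromen-5-yl]oxiran-2-yl}methanone (racemic, one enantiomer drawn) | COCOc1ccc(C(=O)[C@@H]2O[C@H]2c2cc(OC)c(OCOC)c3OC(C)(C)C=Cc23)c(OCOC)c1
F3 | step 6 | 3-[2,4-bis(methoxymethoxy)phenyl]-2-[7-methoxy-8-(methoxymethoxy)-2,2-dimethyl-2H-chromen-5-yl]-3-oxopropanal (racemic) | COCOc1ccc(C(=O)C(C=O)c2cc(OC)c(OCOC)c3OC(C)(C)C=Cc23)c(OCOC)c1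
F4 | step 1 | 4-hydroxy-3-methoxy-5-[(2-methylbut-3-yn-2-yl)oxy]benzaldehyde | COc1cc(C=O)cc(OC(C)(C)C#C)c1O
F5 | step 3 | 3-methoxy-4-(methoxymethoxy)-5-[(2-methylbut-3-en-2-yl)oxy]benzaldehyde | COCOc1c(OC)cc(C=O)cc1OC(C)(C)C=C
F6 | step 3 | 3-hydroxy-5-methoxy-4-(methoxymethoxy)-2-(3-methylbut-2-en-1-yl)benzaldehyde | COCOc1c(OC)cc(C=O)c(CC=C(C)C)c1O
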